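## The problem

- Laxiflorin 12 is a flavanone. Benzene ring A shares the C4a–C8a bond with the dihydropyranone ring C (O1, C2, C3, C4=O), and C2 carries ring B (4-hydroxy-3-methoxyphenyl).
- Ring A is hexasubstituted with carbon and oxygen alternating: C4a acyl, C5 OH, C6 CH2CH2OH, C7 OH, C8 prenyl, C8a O1. No simple arene has this pattern. In any open-chain precursor of ring C the two hydroxyls ortho to the acyl group are nearly alike, so ring closure confuses C6 with C8.
- C2 (S) is the only stereocentre, so nothing in the molecule can control it and it must come from a catalyst or reagent. It is benzylic, bound to O1 and β to the ketone, and is lost by retro-oxa-Michael opening in base, most easily once the 4′-OH is free.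
- The prenyl group beside 7-OH closes to a chroman in strong acid and does not survive ozone, peracids or hydrogenation. A second alkene therefore cannot be degraded to the C2 chain in its presence.
- The 2-hydroxyethyl group lies between two phenols. A leaving group at its end gives a dihydrobenzofuran, and the aldehyde oxidation level gives a benzofuran.
- The plan uses a 3 + 3 match inside ring A. C5(OH)–C6(CH2CH2OH)–C7(OH) is a cyclopropane-1,1-dicarbonyl unit across which water has been added. C4a–C8a(O1)–C8 together with C2, C3 and C4 is, at the chromone level, a 2-alkyl-4-pyranone whose C3 and side-chain α-carbon are the two nucleophilic ends of one dienolate.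
- In that pairing O1 is an ether before ring A exists, and O5 and O7 come from two equivalent ester groups. The 6/8 question cannot arise.

## Retrosynthesis

**12 from 11.** Only four O–acetyl bonds are cut. Acetates are preferred to ethers for two reasons. They leave by acid-catalysed methanolysis, where ring C cannot open, and they turn O5 and O7 from strong donors into weak ones for the preceding step. 11 is no simpler than 12, but it has no acidic proton. The forward reaction must spare the prenyl group and C2.

**11 from 8 and 10.** The C2–C1′ bond is cut. The neighbouring cut O1–C2 leads back either to an open-chain enone (6/8 ambiguity, reversible closure) or to an SN2 reaction at an electron-rich benzylic carbon. C2–C1′ leads instead to the flat chromone 8 and boronic acid 10. 8 has no stereocentre and no ring that opens in base, so all strongly basic and acidic chemistry is placed before the stereocentre exists. Ring B is joined convergently. The forward reaction, a rhodium-catalysed asymmetric 1,4-addition, must find one face of C2=C3 by catalyst control alone under neutral conditions.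

**8 from 7.** Three O–acetyl bonds are cut. 7 carries all carbon atoms of rings A and C. The forward step only has to cap every OH, including the chelated 5-OH.

**7 from 6.** The CH2–OH bond of the side chain is cut and its carbon is tied back to C6 (retro homo-Michael addition). This dearomatises ring A to spirocyclopropane dienone 6. The neighbouring cut C6–CH2 would need a C2 electrophile, a regioselective attack on an arene with two open positions, and a protecting group on the chain. In 6 the chain and both phenols are latent in one unit without any protecting group. The forward reaction asks an external oxygen nucleophile to open the three-membered ring. Strain release and aromatisation drive it, and halide must be absent.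

**6 from 3 and 4 by way of 5.** C5–C4a and C7–C8 are cut, and ring A falls into a C3 dinucleophile and a C3 dielectrophile.
- Cuts that keep ring A (C4–C4a, C8a–O1, C8–CH2) leave the hexasubstituted benzene to be made. This cut removes it: 3 is a monocyclic pyranone with one substituent and 4 is a symmetrical diester.
- 4 has no α-proton, so it can neither quench the dienolate nor form a ketene. Its two esters and its two CH2 groups are equivalent, so no orientation problem exists.
- The annulation is placed at the chromone level, because at the flavanone level the base would enolise C3 and expel O1.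
- The forward reaction needs γ-acylation at C8 followed by C-acylation at C4a.

**3 from 1 and 2.** The bond between the future C8 and the prenyl CH2 is cut. The neighbouring option, prenylation of C8 after ring A exists, would bring back the competition between C- and O-alkylation. Here it is a plain side-chain enolate alkylation of 1 with 2.

**10 from 9.** One O–acetyl bond is cut, so that the protecting groups of both coupling partners match.

## Roads not taken

**Alternative 1:** The most obvious route cuts O1–C2 and C2–C3. The forward key step is Claisen–Schmidt condensation of acetophenone A1 with vanillin A2 to chalcone A3, followed by oxa-Michael closure.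
- A1 still contains the whole problem of ring A. Two different C-alkylations of a phloroacetophenone compete with O-alkylation and with each other.
- In A3 both ortho hydroxyls can close. The 8-(2-hydroxyethyl)-6-prenyl isomer A4 competes unless two nearly equal chelated phenols are told apart by protection.
- The closure is reversible and base-mediated, so enantiocontrol on a simple 2′-hydroxychalcone is weak.
- The chosen plan never has two candidate oxygens and sets C2 irreversibly.

**Alternative 2:** Ring A is kept aromatic and C6–CH2 and C8–CH2 are cut on homoeriodictyol A5. The forward key step is a sigmatropic relay from O5. A 5-O-allyl ether rearranges to C6 and is cleaved and reduced. The 5-O-prenyl ether A6 then undergoes a Claisen–Cope sequence to C8.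
- Regiocontrol is sound, since C6 is the only open ortho position of O5.
- One substituent is installed at a time, however, and the allyl group must be degraded before prenyl arrives.
- About eight linear operations with protecting-group traffic are spent on ring A.
- Two thermal steps are run on a configurationally labile flavanone.
- The chosen plan makes all six positions of ring A in one flask.

**Alternative 3:** C4–C4a and C8–CH2 are cut, using the local twofold axis of ring A through C8a/O1 and C6. The forward key step starts from diiodide A7. Double iodine–lithium exchange, Parham cyclisation onto the Weinreb amide and copper-mediated prenylation of the remaining aryllithium would follow in one flask.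
- The degenerate ring closure is attractive.
- A7, however, needs its O1–C2 bond from Mitsunobu inversion of carbinol A8. A8 is p-alkoxybenzylic and β to a carbonyl, so ionisation and elimination threaten the only stereocentre at the start of the route.
- The symmetric arene needs a run-up of five to six steps.
- The aryloxide is a β-leaving group under organolithium conditions.

Key step: step 2

Assumption: the SMILES is read as 2S (O1 > C1′ > C3 > H), and 1, 2, 4 and 9 are taken as catalogue chemicals.

## Route

Step 1
Reactants: 1 2-methyl-4H-pyran-4-one; 2 1-bromo-3-methylbut-2-ene (prenyl bromide)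
Product: 3 2-(4-methylpent-3-en-1-yl)-4H-pyran-4-one
Conditions: LiHMDS (1.05 equiv), THF, −78 °C; then 2 (1.0 equiv), −78 → −20 °C
Reagents that add atoms: none
Why: Deprotonation of the 2-methyl group gives the linear dienolate, which is alkylated at the exocyclic carbon because only this restores the pyranone; side-chain enolate alkylation of 2-methyl-4-pyranones with allylic halides is standard, and the primary bromide reacts by SN2 at CH2. Near-stoichiometric base and halide limit dialkylation.

Step 2
Reactants: 3 2-(4-methylpent-3-en-1-yl)-4H-pyran-4-one; 4 dimethyl cyclopropane-1,1-dicarboxylate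
Product: 7 5,7-dihydroxy-6-(2-hydroxyethyl)-8-(3-methylbut-2-en-1-yl)-4H-chromen-4-one, via keto ester 5 (not isolated), via spirocyclopropane dienone 6 (not isolated)
Conditions: LiHMDS (3.2 equiv), THF, −78 °C; 4 (1.1 equiv), −78 °C → rt, then 40 °C; then 1 M aq H2SO4/THF, 0 °C → rt
Reagents that add atoms: water (O)
Why: Proposed new method: LiHMDS removes a proton from the side-chain CH2 next to the pyranone (future C8), and the linear dienolate attacks one of the two homotopic esters of 4 through C8, since only γ-attack restores the pyranone (crossed Claisen condensation with a non-enolisable ester, C7–C8 bond, keto ester 5). 5 is deprotonated at once at C8, and its vinylogous β-diketonate, whose charge also resides on C4a (C3 of the pyranone), closes ring A on the second ester by a 6-(enolexo)-exo-trig Dieckmann acylation (C5–C4a bond), after which loss of the C4a proton gives the enolate of 6. The closest known reaction types are the α,α′-annulation of enol ethers and ketone enolates with 2,2-disubstituted malonyl units to cyclohexane-1,3,5-triones (Effenberger type) and the [3+3] cyclisation/homo-Michael domino of 1,3-bis(silyl enol ethers) with 1,1-diacylcyclopropanes, where a spirocyclopropane is likewise opened with aromatisation; neither has been run on a 4-pyranone or at the ester oxidation level. O-Acylation cannot compete in the ring closure, because O1 is already the ring ether and closure on O4 would need an eight-membered ring, so the oxygen on C8a stays distinct from O5 and O7. Attack at carbonyl rather than at the cyclopropane is secured by the hard lithium dienolate at low temperature and by the fact that 6 exists only as a delocalised anion until the quench. On acidification neutral 6, a 6,6-disubstituted cyclohexadienone with a doubly activated three-membered ring, is attacked by water at either of its equivalent CH2 groups in an SN2-type homo-conjugate addition, and strain release plus aromatisation set free 5-OH, 7-OH and the CH2CH2OH chain together. The flanking enol oxygens cannot reach the backside of the breaking C6–CH2 bond and no halide is present, so the dihydrobenzofuran that a 2-haloethyl intermediate would give is avoided. No stereocentre survives the step, since C8 of racemic 5 is planarised.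

Step 3
Reactants: 7 5,7-dihydroxy-6-(2-hydroxyethyl)-8-(3-methylbut-2-en-1-yl)-4H-chromen-4-one
Product: 8 6-(2-acetoxyethyl)-8-(3-methylbut-2-en-1-yl)-4-oxo-4H-chromene-5,7-diyl diacetate
Conditions: Ac2O (6 equiv), pyridine, DMAP (10 mol %), CH2Cl2, rt → 40 °C
Reagents that add atoms: acetic anhydride (CC(=O)OC(C)=O)
Why: DMAP-catalysed exhaustive O-acetylation, which also reaches the chelated 5-OH. The acetates remove the acidic protons and the O4/O5 chelate site that would bind rhodium, and they weaken the donor effect of O5 and O7 so that C2 becomes a better acceptor.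

Step 4
Reactants: 9 (4-hydroxy-3-methoxyphenyl)boronic acid
Product: 10 (4-acetoxy-3-methoxyphenyl)boronic acid
Conditions: Ac2O (1.5 equiv), pyridine, CH2Cl2, 0 °C → rt; aqueous work-up at pH 4–5
Reagents that add atoms: acetic anhydride (CC(=O)OC(C)=O)
Why: Simple phenol acetylation; boron-bound acetate is hydrolysed again on aqueous work-up. The acetate slows protodeboronation of the otherwise very electron-rich arylboronic acid and matches the protecting groups of 8.

Step 5
Reactants: 8 6-(2-acetoxyethyl)-8-(3-methylbut-2-en-1-yl)-4-oxo-4H-chromene-5,7-diyl diacetate; 10 (4-acetoxy-3-methoxyphenyl)boronic acid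
Product: 11 (2S)-6-(2-acetoxyethyl)-2-(4-acetoxy-3-methoxyphenyl)-8-(3-methylbut-2-en-1-yl)-4-oxochromane-5,7-diyl diacetate
Conditions: [Rh(OH)(cod)]2 (2.5 mol %), (S)-MeO-F12-BIPHEP (5.5 mol %), 10 (2 equiv), CH2Cl2/H2O, 25–35 °C
Reagents that add atoms: none
Why: Rhodium-catalysed asymmetric 1,4-addition of an arylboronic acid (Hayashi–Miyaura reaction), a type with close precedent on chromones: transmetalation, enantio-determining insertion of C2=C3 into aryl–Rh, and hydrolysis of the oxa-π-allyl rhodium. C2 is set by the ligand alone; by the quadrant model valid for cyclic enones the (S)-biaryl diphosphine should deliver the aryl group to the Re face of C2 and give 2S, and the antipodal ligand is available should the sense be opposite. The base-free two-phase medium keeps the acetates and the new stereocentre intact, and the trisubstituted prenyl alkene does not insert.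

Step 6
Reactants: 11 (2S)-6-(2-acetoxyethyl)-2-(4-acetoxy-3-methoxyphenyl)-8-(3-methylbut-2-en-1-yl)-4-oxochromane-5,7-diyl diacetate
Product: 12 laxiflorin, (2S)-5,7-dihydroxy-6-(2-hydroxyethyl)-2-(4-hydroxy-3-methoxyphenyl)-8-(3-methylbut-2-en-1-yl)chroman-4-one
Conditions: HCl (0.5 M) in MeOH, argon, 0 °C → rt
Reagents that add atoms: none
Why: Acid-catalysed transesterification removes all four acetates as methyl acetate. Ring C cannot open, because the retro-oxa-Michael path needs an enolate or phenoxide. Dilute methanolic HCl at or below room temperature is the medium in which acetal protecting groups are commonly removed from prenylated flavanones.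

## Compound list

1 | 2-methyl-4H-pyran-4-one | CC1=CC(=O)C=CO1 | starting material
2 | 1-bromo-3-methylbut-2-ene (prenyl bromide) | CC(C)=CCBr | starting material
3 | 2-(4-methylpent-3-en-1-yl)-4H-pyran-4-one | CC(C)=CCCC1=CC(=O)C=CO1 | intermediate
4 | dimethyl cyclopropane-1,1-dicarboxylate | COC(=O)C1(CC1)C(=O)OC | starting material
5 | methyl 1-[5-methyl-2-(4-oxo-4H-pyran-2-yl)hex-4-enoyl]cyclopropane-1-carboxylate (keto ester, racemic, present as lithium enolate) | COC(=O)C1(CC1)C(=O)C(CC=C(C)C)C2=CC(=O)C=CO2 | intermediate
6 | 7-hydroxy-8-(3-methylbut-2-en-1-yl)spiro[chromene-6,1'-cyclopropane]-4,5-dione (spirocyclopropane dienone, present as lithium enolate until the quench) | O=C1C=COC2=C1C(=O)C3(CC3)C(O)=C2CC=C(C)C | intermediate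
7 | 5,7-dihydroxy-6-(2-hydroxyethyl)-8-(3-methylbut-2-en-1-yl)-4H-chromen-4-one | O=c1ccoc2c1c(O)c(CCO)c(O)c2CC=C(C)C | intermediate
8 | 6-(2-acetoxyethyl)-8-(3-methylbut-2-en-1-yl)-4-oxo-4H-chromene-5,7-diyl diacetate | O=c1ccoc2c1c(OC(C)=O)c(CCOC(C)=O)c(OC(C)=O)c2CC=C(C)C | intermediate
9 | (4-hydroxy-3-methoxyphenyl)boronic acid | COc1cc(B(O)O)ccc1O | starting material
10 | (4-acetoxy-3-methoxyphenyl)boronic acid | COc1cc(B(O)O)ccc1OC(C)=O | intermediate
11 | (2S)-6-(2-acetoxyethyl)-2-(4-acetoxy-3-methoxyphenyl)-8-(3-methylbut-2-en-1-yl)-4-oxochromane-5,7-diyl diacetate | COc1cc([C@@H]2CC(=O)c3c(OC(C)=O)c(CCOC(C)=O)c(OC(C)=O)c(CC=C(C)C)c3O2)ccc1OC(C)=O | intermediate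
12 | laxiflorin, (2S)-5,7-dihydroxy-6-(2-hydroxyethyl)-2-(4-hydroxy-3-methoxyphenyl)-8-(3-methylbut-2-en-1-yl)chroman-4-one | COc1cc([C@@H]2CC(=O)c3c(O)c(CCO)c(O)c(CC=C(C)C)c3O2)ccc1O | target

## Step count and least certain steps

Total steps: 6. Longest linear sequence: 5 (steps 1, 2, 3, 5, 6, from 1).

**Step 2 (key step, Proposed new method).**
- *What may go wrong.* The crossed Claisen condensation joins a secondary, delocalised dienolate to an α-quaternary ester and may be slow. The dienolate could then add to pyranone rings, or methoxide or the dienolate could open the three-membered ring before ring A is closed. Alternatively, closure through C4a may stall at the stage of 5, with retro-Claisen cleavage on work-up.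
- *Fallback (known chemistry).* It gives up 3 and 4, sets out from prenyl bromide 2 and comes back to the route at 7.
  - Commercial 5,7-dihydroxy-4H-chromen-4-one F1 is protected at the non-chelated 7-OH (MOMCl, i-Pr2NEt) as 5-hydroxy-7-(methoxymethoxy)-4H-chromen-4-one F2.
  - F2 is allylated at O5 (allyl bromide, K2CO3) to 5-(allyloxy)-7-(methoxymethoxy)-4H-chromen-4-one F3.
  - Aromatic Claisen rearrangement can only end at C6, the single open ortho position of O5. It gives 6-allyl-5-hydroxy-7-(methoxymethoxy)-4H-chromen-4-one F4.
  - Lemieux–Johnson cleavage gives [5-hydroxy-7-(methoxymethoxy)-4-oxo-4H-chromen-6-yl]acetaldehyde F5. Aldehyde-selective reduction with NaBH(OAc)3 then gives 5-hydroxy-6-(2-hydroxyethyl)-7-(methoxymethoxy)-4H-chromen-4-one F6, before any prenyl group is present.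
  - Phenol-selective O-alkylation with 2 (K2CO3) gives 6-(2-hydroxyethyl)-7-(methoxymethoxy)-5-[(3-methylbut-2-en-1-yl)oxy]-4H-chromen-4-one F7.
  - Eu(fod)3-catalysed Claisen–Cope sequence of F7 gives 5-hydroxy-6-(2-hydroxyethyl)-7-(methoxymethoxy)-8-(3-methylbut-2-en-1-yl)-4H-chromen-4-one F8. The ortho position is blocked, so the inverted allyl group moves on to the para position C8.
  - Methanolic HCl removes the acetal and delivers 7.

**Step 5.**
- *What may go wrong.* Turnover on an electron-rich chromone with both peri positions substituted may be slow. Protodeboronation would then consume 10, a second 1,2-addition to the product ketone could occur, or facial selectivity could be insufficient.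
- *Fallback.* Resolution replaces asymmetric C–C bond formation. It sets out from 8 and 10 and comes back at 11. The arylation is run with an achiral catalyst ([Rh(OH)(cod)]2 alone) to give racemic 6-(2-acetoxyethyl)-2-(4-acetoxy-3-methoxyphenyl)-8-(3-methylbut-2-en-1-yl)-4-oxochromane-5,7-diyl diacetate F9. Kinetic resolution follows by asymmetric transfer hydrogenation (Noyori–Ikariya TsDPEN catalyst, HCO2H/Et3N), with the catalyst enantiomer that reduces the 2R ketone. This converts that enantiomer into (2R,4R)-6-(2-acetoxyethyl)-2-(4-acetoxy-3-methoxyphenyl)-4-hydroxy-8-(3-methylbut-2-en-1-yl)chromane-5,7-diyl diacetate F10, which is separated, and leaves (2S)-11.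

**Step 6.**
- *What may go wrong.* Methanolysis of the hindered aryl acetates and the primary acetate may be slow and force long acid exposure. The prenyl group could then cyclise onto 7-OH or add methanol across the alkene. A change to base would open ring C and racemise C2.
- *Fallback.* Fluoride-labile groups replace the acyl groups. It sets out from 7 and 9 and comes back at 12.
  - 7 is silylated (TBSOTf, 2,6-lutidine) to 5,7-bis[(tert-butyldimethylsilyl)oxy]-6-{2-[(tert-butyldimethylsilyl)oxy]ethyl}-8-(3-methylbut-2-en-1-yl)-4H-chromen-4-one F11.
  - 9 is silylated (TBSCl, imidazole, aqueous work-up) to {4-[(tert-butyldimethylsilyl)oxy]-3-methoxyphenyl}boronic acid F12.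
  - The rhodium-catalysed addition of step 5 joins them to (2S)-5,7-bis[(tert-butyldimethylsilyl)oxy]-6-{2-[(tert-butyldimethylsilyl)oxy]ethyl}-2-{4-[(tert-butyldimethylsilyl)oxy]-3-methoxyphenyl}-8-(3-methylbut-2-en-1-yl)chroman-4-one F13.
  - Et3N·3HF in THF, a weakly acidic medium harmless to prenyl and C2, gives 12.

## Further compounds

F1 | step 2 | 5,7-dihydroxy-4H-chromen-4-one | O=c1ccoc2cc(O)cc(O)c12
F2 | step 2 | 5-hydroxy-7-(methoxymethoxy)-4H-chromen-4-one | O=c1ccoc2cc(OCOC)cc(O)c12
F3 | step 2 | 5-(allyloxy)-7-(methoxymethoxy)-4H-chromen-4-one | O=c1ccoc2cc(OCOC)cc(OCC=C)c12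
F4 | step 2 | 6-allyl-5-hydroxy-7-(methoxymethoxy)-4H-chromen-4-one | O=c1ccoc2cc(OCOC)c(CC=C)c(O)c12
F5 | step 2 | [5-hydroxy-7-(methoxymethoxy)-4-oxo-4H-chromen-6-yl]acetaldehyde | O=c1ccoc2cc(OCOC)c(CC=O)c(O)c12
F6 | step 2 | 5-hydroxy-6-(2-hydroxyethyl)-7-(methoxymethoxy)-4H-chromen-4-one | O=c1ccoc2cc(OCOC)c(CCO)c(O)c12
F7 | step 2 | 6-(2-hydroxyethyl)-7-(methoxymethoxy)-5-[(3-methylbut-2-en-1-yl)oxy]-4H-chromen-4-one | O=c1ccoc2cc(OCOC)c(CCO)c(OCC=C(C)C)c12
F8 | step 2 | 5-hydroxy-6-(2-hydroxyethyl)-7-(methoxymethoxy)-8-(3-methylbut-2-en-1-yl)-4H-chromen-4-one | O=c1ccoc2c(CC=C(C)C)c(OCOC)c(CCO)c(O)c12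
F9 | step 5 | racemic 6-(2-acetoxyethyl)-2-(4-acetoxy-3-methoxyphenyl)-8-(3-methylbut-2-en-1-yl)-4-oxochromane-5,7-diyl diacetate | COc1cc(C2CC(=O)c3c(OC(C)=O)c(CCOC(C)=O)c(OC(C)=O)c(CC=C(C)C)c3O2)ccc1OC(C)=O
F10 | step 5 | (2R,4R)-6-(2-acetoxyethyl)-2-(4-acetoxy-3-methoxyphenyl)-4-hydroxy-8-(3-methylbut-2-en-1-yl)chromane-5,7-diyl diacetate | COc1cc([C@H]2C[C@@H](O)c3c(OC(C)=O)c(CCOC(C)=O)c(OC(C)=O)c(CC=C(C)C)c3O2)ccc1OC(C)=O
F11 | step 6 | 5,7-bis[(tert-butyldimethylsilyl)oxy]-6-{2-[(tert-butyldimethylsilyl)oxy]ethyl}-8-(3-methylbut-2-en-1-yl)-4H-chromen-4-one | O=c1ccoc2c1c(O[Si](C)(C)C(C)(C)C)c(CCO[Si](C)(C)C(C)(C)C)c(O[Si](C)(C)C(C)(C)C)c2CC=C(C)C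
F12 | step 6 | {4-[(tert-butyldimethylsilyl)oxy]-3-methoxyphenyl}boronic acid | COc1cc(B(O)O)ccc1O[Si](C)(C)C(C)(C)C
F13 | step 6 | (2S)-5,7-bis[(tert-butyldimethylsilyl)oxy]-6-{2-[(tert-butyldimethylsilyl)oxy]ethyl}-2-{4-[(tert-butyldimethylsilyl)oxy]-3-methoxyphenyl}-8-(3-methylbut-2-en-1-yl)chroman-4-one | COc1cc([C@@H]2CC(=O)c3c(O[Si](C)(C)C(C)(C)C)c(CCO[Si](C)(C)C(C)(C)C)c(O[Si](C)(C)C(C)(C)C)c(CC=C(C)C)c3O2)ccc1O[Si](C)(C)C(C)(C)C
A1 | alternative 1 | 1-[2,4,6-trihydroxy-3-(2-hydroxyethyl)-5-(3-methylbut-2-en-1-yl)phenyl]ethan-1-one | CC(=O)c1c(O)c(CCO)c(O)c(CC=C(C)C)c1O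
A2 | alternative 1 | vanillin (4-hydroxy-3-methoxybenzaldehyde) | COc1cc(C=O)ccc1O
A3 | alternative 1 | (E)-3-(4-hydroxy-3-methoxyphenyl)-1-[2,4,6-trihydroxy-3-(2-hydroxyethyl)-5-(3-methylbut-2-en-1-yl)phenyl]prop-2-en-1-one | COc1cc(/C=C/C(=O)c2c(O)c(CCO)c(O)c(CC=C(C)C)c2O)ccc1O
A4 | alternative 1 | 5,7-dihydroxy-8-(2-hydroxyethyl)-2-(4-hydroxy-3-methoxyphenyl)-6-(3-methylbut-2-en-1-yl)chroman-4-one | COc1cc(C2CC(=O)c3c(O)c(CC=C(C)C)c(O)c(CCO)c3O2)ccc1O
A5 | alternative 2 | homoeriodictyol, (2S)-5,7-dihydroxy-2-(4-hydroxy-3-methoxyphenyl)chroman-4-one | COc1cc([C@@H]2CC(=O)c3c(O)cc(O)cc3O2)ccc1O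
A6 | alternative 2 | (2S)-6-(2-hydroxyethyl)-7-(methoxymethoxy)-2-[3-methoxy-4-(methoxymethoxy)phenyl]-5-[(3-methylbut-2-en-1-yl)oxy]chroman-4-one | COc1cc([C@@H]2CC(=O)c3c(OCC=C(C)C)c(CCO)c(OCOC)cc3O2)ccc1OCOC
A7 | alternative 3 | (3S)-3-{2,6-diiodo-3,5-bis(methoxymethoxy)-4-[2-(methoxymethoxy)ethyl]phenoxy}-N-methoxy-3-[3-methoxy-4-(methoxymethoxy)phenyl]-N-methylpropanamide | COCOCCc1c(OCOC)c(I)c(O[C@@H](CC(=O)N(C)OC)c2ccc(OCOC)c(OC)c2)c(I)c1OCOC
A8 | alternative 3 | (3R)-3-hydroxy-N-methoxy-3-[3-methoxy-4-(methoxymethoxy)phenyl]-N-methylpropanamide | COCOc1ccc(cc1OC)[C@H](O)CC(=O)N(C)OC
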